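The wanted product is the activated form, which passes on to the ring, so its curve rises, peaks and falls.

- beta: substrate 0.10 M; activator 2.2 equiv; run made earlier
- flask: substrate 0.10 M; activator 1.10 equiv; time 1.5 h
beta run (percent of the substrate charged)

| time / min | activated form / % | ring / % | substrate / % |
|---|---|---|---|
| 1.33 | 25 | 11 | 15 |
| 2.50 | 18 | 24 | 4 |
| 4.00 | 10 | 32 | 1 |
| 6.00 | 5 | 38 | 0 |
| 10.0 | 0 | 41 | 1 |
| 20.0 | 1 | 41 | 0 |

(standard deviation of a reading: 1.5 percentage points)

1. time up to 1.5 h at which activated form stands highest, in min
2. the amount of activated form, in percent of the substrate charged, at that time

1. Slope. In the beta run, activated form and ring together stand at 36.0% by 1.33 min, a mean slope of 0.271 min⁻¹ as a fraction of the charge.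

2. Knee. The highest beta reading of activated form is 25% at 1.33 min, with substrate already at 15%.

3. Crossing. By 2.50 min the beta ring reads 24%, above activated form at 18%.

4. Tail. Beta activated form then falls to 5% by 6.00 min, a half-life of 1.89 min as read. That is short against 1.5 h, so the curve in the flask should also run down to zero.

5. Rule. The beta run has one activator charge, so it cannot show whether the substrate loss needs activator. This reckoning assumes it does not. On that assumption substrate should fall in the flask as in beta, the knee should stay near 1.33 min, and the height should follow the activator charge. The peak per equivalent, as read, is 11.4%: the highest beta reading of activated form divided by the equivalents of activator in beta. The flask should therefore peak near 12.5%.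

6. Forecast. It takes the side loss as “apparently with the same activator dependence” and gives 18.7% at 1.7 min, higher than this reckoning.

The flask gives 12.0% at 1.25 min, against 12.5% from the peak per equivalent.

    activated form → ring (k = 0.00777 s⁻¹)
    substrate + activated form → open dimer (k = 0.0559 L mol⁻¹ s⁻¹)
    substrate + activator → activated form (k = 0.0582 L mol⁻¹ s⁻¹)
    2 substrate → homo dimer (k = 0.177 L mol⁻¹ s⁻¹)

At the start, with its charges, the flask sends substrate into homo dimer 5.53 times as fast as into activated form, by a step that takes no activator. At the best time homo dimer in the flask holds 59.7% of the substrate charged, each dimer counted as two, against 12.0% in activated form. The neighbour flask with 0.660 equiv gets 7.52% from the peak per equivalent and peaks at 7.58%.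

The data were generated by integration for substances that don't exist, and the scatter is random.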